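**Plan**

1. Retrosynthetic cuts, in order: the two silyl ethers; the ring A C1–C7 bond (aryl iodide plus aldehyde); the amide C–N bond; the indole C5–O–C8 ether; the ring A–O–ring B diaryl ether, with the ring A phenol oxygen derived from an aldehyde carbon.
2. Enabling feature: C7 is a benzylic carbinol between C1 of ring A (the trioxygenated benzene; C1 is para to the phenol oxygen, where a phenol iodinates) and the C8 methine that carries the indol-5-yloxy group and the CH2OH arm. The C1–C7 bond is therefore the addition of an aryl metal to an α-aryloxy aldehyde.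
3. Forward order: the ring A–ring B iodo acid (4 steps) and the serotonin glyceryl ether (4 steps) are joined as the amide, the primary alcohol is oxidised, and the 21-membered ring (the only ring made) is closed at C1–C7; fluoride then frees the phenol and the primary alcohol.
4. Stereochemistry: C8 comes from (R)-3-(benzyloxy)propane-1,2-diol with one Mitsunobu inversion; C7 is set in the ring closure by Felkin–Anh attack anti to the C8–O bond; the E-alkene is bought in with methyl (E)-4-hydroxycinnamate.

Key step: step 11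

Remark: serotonin is taken as its commercial hydrochloride. C7, C8 and C9 denote the carbinol carbon, the aryloxy methine and the CH2OH carbon; ring A is the trioxygenated benzene and ring B the para-disubstituted one.

**Route**

Step 1
Reactants: 1 methyl (E)-4-hydroxycinnamate; 2 2-fluoro-6-methoxybenzaldehyde
Product: 3 methyl (E)-3-[4-(2-formyl-3-methoxyphenoxy)phenyl]acrylate
Conditions: K2CO3, DMF, 110 °C
Reagents that add atoms: none
Why: Nucleophilic aromatic substitution (SNAr), in which the ortho-formyl group activates the C–F bond toward the phenoxide, so the diaryl ether is placed next to the carbon that will become the ring A phenol without any regiochemical choice.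

Step 2
Reactants: 3 methyl (E)-3-[4-(2-formyl-3-methoxyphenoxy)phenyl]acrylate
Product: 5 (E)-3-[4-(2-hydroxy-3-methoxyphenoxy)phenyl]acrylic acid, via aryl formate 4 (not isolated)
Conditions: mCPBA, CH2Cl2, 0 °C to rt; aq. Na2SO3/NaHCO3 wash; then NaOH, THF–MeOH–H2O, rt; 1 M HCl
Reagents that add atoms: mCPBA, O=C(OO)c1cccc(Cl)c1; sodium hydroxide, [Na+].[OH-]
Why: Baeyer–Villiger (Dakin-type) oxidation, in which the electron-rich 2,6-dioxygenated aryl group migrates to oxygen to give the formate while the electron-poor acrylate is not epoxidised, followed by saponification that frees the phenol and the carboxylic acid together.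

Step 3
Reactants: 5 (E)-3-[4-(2-hydroxy-3-methoxyphenoxy)phenyl]acrylic acid
Product: 6 (E)-3-[4-(2-hydroxy-5-iodo-3-methoxyphenoxy)phenyl]acrylic acid
Conditions: NIS, MeCN, 0 °C to rt
Reagents that add atoms: N-iodosuccinimide, O=C1CCC(=O)N1I
Why: Electrophilic aromatic iodination, directed by the free phenol to its para position because both ortho positions are blocked by the methoxy and aryloxy groups (the pattern by which 2,6-dialkoxyphenols are halogenated at C4), while ring B and the acrylic acid are far less nucleophilic.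

Step 4
Reactants: 6 (E)-3-[4-(2-hydroxy-5-iodo-3-methoxyphenoxy)phenyl]acrylic acid
Product: 8 (E)-3-[4-(2-{[tert-butyl(dimethyl)silyl]oxy}-5-iodo-3-methoxyphenoxy)phenyl]acrylic acid, via bis-silyl derivative 7 (not isolated)
Conditions: TBSCl, imidazole, DMF, rt; then AcOH–THF–H2O, rt
Reagents that add atoms: tert-butyldimethylsilyl chloride, CC(C)(C)[Si](C)(C)Cl
Why: Silylation of the phenol and the acid followed by selective hydrolysis of the labile silyl ester under mild aqueous acid, which the hindered aryl silyl ether (flanked by two ortho substituents) should survive.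

Step 5
Reactants: 9 (R)-3-(benzyloxy)propane-1,2-diol
Product: 10 (2S)-1-(benzyloxy)-3-[(tert-butyldiphenylsilyl)oxy]propan-2-ol
Conditions: TBDPSCl, imidazole, CH2Cl2, 0 °C
Reagents that add atoms: tert-butyldiphenylsilyl chloride, CC(C)(C)[Si](Cl)(c1ccccc1)c1ccccc1
Why: Silyl ether formation in which the bulky silyl chloride reacts only at the primary hydroxyl; the stereocentre is not touched and its descriptor changes from R to S merely because the silyloxymethyl arm now outranks the benzyloxymethyl arm.

Step 6
Reactants: 11 serotonin hydrochloride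
Product: 12 benzyl N-[2-(5-hydroxy-1H-indol-3-yl)ethyl]carbamate
Conditions: CbzOSu, NaHCO3, THF–H2O, 0 °C to rt
Reagents that add atoms: N-(benzyloxycarbonyloxy)succinimide, O=C(OCc1ccccc1)ON1C(=O)CCC1=O
Why: Carbamate formation with an active carbonate, in which the aliphatic amine is acylated much faster under bicarbonate than the phenol or the indole nitrogen, leaving the 5-hydroxyl free for the ether formation.

Step 7
Reactants: 12 benzyl N-[2-(5-hydroxy-1H-indol-3-yl)ethyl]carbamate; 10 (2S)-1-(benzyloxy)-3-[(tert-butyldiphenylsilyl)oxy]propan-2-ol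
Product: 13 benzyl N-{2-[5-({(2R)-1-(benzyloxy)-3-[(tert-butyldiphenylsilyl)oxy]propan-2-yl}oxy)-1H-indol-3-yl]ethyl}carbamate
Conditions: PPh3, DIAD, THF, 0 °C to 40 °C
Reagents that add atoms: none
Why: Mitsunobu etherification, in which the hydroxyindole displaces the oxyphosphonium-activated secondary alcohol by SN2 with inversion, turning the (S)-carbinol into the (R)-aryl ether that becomes C8 (8S) of the target, while the carbamate and indole N–H bonds are too weakly acidic to compete.

Step 8
Reactants: 13 benzyl N-{2-[5-({(2R)-1-(benzyloxy)-3-[(tert-butyldiphenylsilyl)oxy]propan-2-yl}oxy)-1H-indol-3-yl]ethyl}carbamate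
Product: 14 (2R)-2-{[3-(2-aminoethyl)-1H-indol-5-yl]oxy}-3-[(tert-butyldiphenylsilyl)oxy]propan-1-ol
Conditions: H2 (1 atm), Pd(OH)2 on carbon, EtOH–AcOH (10:1), rt; aq. NaHCO3 work-up
Reagents that add atoms: none
Why: Catalytic hydrogenolysis that cleaves the benzyl carbamate and the primary benzyl ether together (acetic acid keeps the liberated amine protonated so that it does not slow the ether cleavage), whereas the silyl ether, the non-benzylic aryl alkyl ether and the indole are inert, and the step is placed before the alkene and the iodide enter.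

Step 9
Reactants: 8 (E)-3-[4-(2-{[tert-butyl(dimethyl)silyl]oxy}-5-iodo-3-methoxyphenoxy)phenyl]acrylic acid; 14 (2R)-2-{[3-(2-aminoethyl)-1H-indol-5-yl]oxy}-3-[(tert-butyldiphenylsilyl)oxy]propan-1-ol
Product: 15 (E)-N-{2-[5-({(2R)-1-[(tert-butyldiphenylsilyl)oxy]-3-hydroxypropan-2-yl}oxy)-1H-indol-3-yl]ethyl}-3-[4-(2-{[tert-butyl(dimethyl)silyl]oxy}-5-iodo-3-methoxyphenoxy)phenyl]acrylamide
Conditions: DIC, HOBt, CH2Cl2–DMF, 0 °C to rt
Reagents that add atoms: none
Why: Carbodiimide/HOBt amide coupling, in which the primary amine reacts with the active ester far faster than the primary alcohol, so N-acylation is chemoselective and the E-alkene, the aryl iodide and both silyl ethers are untouched.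

Step 10
Reactants: 15 (E)-N-{2-[5-({(2R)-1-[(tert-butyldiphenylsilyl)oxy]-3-hydroxypropan-2-yl}oxy)-1H-indol-3-yl]ethyl}-3-[4-(2-{[tert-butyl(dimethyl)silyl]oxy}-5-iodo-3-methoxyphenoxy)phenyl]acrylamide
Product: 16 (E)-N-{2-[5-({(2S)-1-[(tert-butyldiphenylsilyl)oxy]-3-oxopropan-2-yl}oxy)-1H-indol-3-yl]ethyl}-3-[4-(2-{[tert-butyl(dimethyl)silyl]oxy}-5-iodo-3-methoxyphenoxy)phenyl]acrylamide (seco iodo aldehyde)
Conditions: Dess–Martin periodinane, CH2Cl2, 0 °C to rt; used at once
Reagents that add atoms: none
Why: Dess–Martin oxidation, a near-neutral oxidant that stops at the aldehyde and is known to spare indole N–H, secondary amides, aryl iodides and silyl ethers, so the α-aryloxy stereocentre should be retained if the aldehyde is carried forward immediately.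

Step 11
Reactants: 16 seco iodo aldehyde
Product: 18 bis-silyl macrocycle (7R,8S), the 21-membered ring with free C7 hydroxyl, ring A O-TBS ether and C9 O-TBDPS ether, via arylchromium dichloride 17 (not isolated)
Conditions: CrCl2 (15 equiv), NiCl2 (0.1 equiv), degassed DMSO–THF, rt, 2 mM, slow addition of 16
Reagents that add atoms: none
Why: NiCl2 is reduced by CrCl2 to zerovalent nickel, which inserts into the ring A C–I bond; the aryl group is passed on to trivalent chromium (17), and this weakly basic, oxophilic aryl metal adds to the tethered aldehyde, the chromium alkoxide being protonated on work-up. The closest known reaction type is the Nozaki–Hiyama–Kishi coupling of aryl and alkenyl iodides with aldehydes, an established macrocyclisation method, in which reductive metalation turns one of two electrophilic carbons into the nucleophile. The 21-membered ring closes in the exo-trig mode, the carbonyl oxygen ending outside the ring as the C7 hydroxyl. The new C7 centre is controlled by C8: in the polar Felkin–Anh arrangement the aryl group approaches anti to the C8–OAr bond and past the C8 hydrogen, which gives the 7R carbinol of the anti (erythro) 7R,8S pair, and because the aryloxy and the bulky silyloxy oxygens are poor donors a chelated arrangement leading to the 7S epimer is not expected to compete. The step needs ring closure to win over intermolecular coupling, which high dilution and slow addition secure, and it needs chemoselectivity for the aldehyde, which the arylchromium reagent provides by ignoring the amide, the acrylamide double bond, the indole N–H and both silyl ethers.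

Step 12
Reactants: 18 bis-silyl macrocycle (7R,8S)
Product: 19 CNP0276372.1 (target)
Conditions: TBAF, AcOH, THF, 0 °C to rt
Reagents that add atoms: none
Why: Fluoride-mediated desilylation, in which fluoride attacks silicon of both the aryl and the primary alkyl silyl ether while acetic acid buffers the phenoxide so that the para-hydroxybenzylic carbinol is not exposed to strong base, and no stereocentre is involved.

**Compound list**

1 | methyl (E)-4-hydroxycinnamate | COC(=O)/C=C/c1ccc(O)cc1 | starting material
2 | 2-fluoro-6-methoxybenzaldehyde | COc1cccc(F)c1C=O | starting material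
3 | methyl (E)-3-[4-(2-formyl-3-methoxyphenoxy)phenyl]acrylate | COC(=O)/C=C/c1ccc(Oc2cccc(OC)c2C=O)cc1 | intermediate
4 | methyl (E)-3-{4-[2-(formyloxy)-3-methoxyphenoxy]phenyl}acrylate (aryl formate, not isolated) | COC(=O)/C=C/c1ccc(Oc2cccc(OC)c2OC=O)cc1 | intermediate
5 | (E)-3-[4-(2-hydroxy-3-methoxyphenoxy)phenyl]acrylic acid | OC(=O)/C=C/c1ccc(Oc2cccc(OC)c2O)cc1 | intermediate
6 | (E)-3-[4-(2-hydroxy-5-iodo-3-methoxyphenoxy)phenyl]acrylic acid | OC(=O)/C=C/c1ccc(Oc2cc(I)cc(OC)c2O)cc1 | intermediate
7 | tert-butyldimethylsilyl (E)-3-[4-(2-{[tert-butyl(dimethyl)silyl]oxy}-5-iodo-3-methoxyphenoxy)phenyl]acrylate (bis-silyl derivative, not isolated) | CC(C)(C)[Si](C)(C)OC(=O)/C=C/c1ccc(Oc2cc(I)cc(OC)c2O[Si](C)(C)C(C)(C)C)cc1 | intermediate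
8 | (E)-3-[4-(2-{[tert-butyl(dimethyl)silyl]oxy}-5-iodo-3-methoxyphenoxy)phenyl]acrylic acid | OC(=O)/C=C/c1ccc(Oc2cc(I)cc(OC)c2O[Si](C)(C)C(C)(C)C)cc1 | intermediate
9 | (R)-3-(benzyloxy)propane-1,2-diol | O[C@@H](COCc1ccccc1)CO | starting material
10 | (2S)-1-(benzyloxy)-3-[(tert-butyldiphenylsilyl)oxy]propan-2-ol | O[C@@H](COCc1ccccc1)CO[Si](c1ccccc1)(c1ccccc1)C(C)(C)C | intermediate
11 | serotonin hydrochloride, 3-(2-aminoethyl)-1H-indol-5-ol hydrochloride | Cl.NCCc1c[nH]c2ccc(O)cc12 | starting material
12 | benzyl N-[2-(5-hydroxy-1H-indol-3-yl)ethyl]carbamate | O=C(OCc1ccccc1)NCCc1c[nH]c2ccc(O)cc12 | intermediate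
13 | benzyl N-{2-[5-({(2R)-1-(benzyloxy)-3-[(tert-butyldiphenylsilyl)oxy]propan-2-yl}oxy)-1H-indol-3-yl]ethyl}carbamate | O=C(OCc1ccccc1)NCCc1c[nH]c2ccc(O[C@H](COCc3ccccc3)CO[Si](c3ccccc3)(c3ccccc3)C(C)(C)C)cc12 | intermediate
14 | (2R)-2-{[3-(2-aminoethyl)-1H-indol-5-yl]oxy}-3-[(tert-butyldiphenylsilyl)oxy]propan-1-ol | NCCc1c[nH]c2ccc(O[C@H](CO)CO[Si](c3ccccc3)(c3ccccc3)C(C)(C)C)cc12 | intermediate
15 | (E)-N-{2-[5-({(2R)-1-[(tert-butyldiphenylsilyl)oxy]-3-hydroxypropan-2-yl}oxy)-1H-indol-3-yl]ethyl}-3-[4-(2-{[tert-butyl(dimethyl)silyl]oxy}-5-iodo-3-methoxyphenoxy)phenyl]acrylamide | O=C(/C=C/c1ccc(Oc2cc(I)cc(OC)c2O[Si](C)(C)C(C)(C)C)cc1)NCCc1c[nH]c2ccc(O[C@H](CO)CO[Si](c3ccccc3)(c3ccccc3)C(C)(C)C)cc12 | intermediate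
16 | seco iodo aldehyde, (E)-N-{2-[5-({(2S)-1-[(tert-butyldiphenylsilyl)oxy]-3-oxopropan-2-yl}oxy)-1H-indol-3-yl]ethyl}-3-[4-(2-{[tert-butyl(dimethyl)silyl]oxy}-5-iodo-3-methoxyphenoxy)phenyl]acrylamide | O=C[C@H](CO[Si](C(C)(C)C)(c1ccccc1)c1ccccc1)Oc1ccc2[nH]cc(CCNC(=O)/C=C/c3ccc(Oc4cc(I)cc(OC)c4O[Si](C)(C)C(C)(C)C)cc3)c2c1 | intermediate
17 | arylchromium dichloride of 16 (iodine replaced by CrCl2, trivalent chromium; not isolated) | O=C[C@H](CO[Si](C(C)(C)C)(c1ccccc1)c1ccccc1)Oc1ccc2[nH]cc(CCNC(=O)/C=C/c3ccc(Oc4cc([Cr](Cl)Cl)cc(OC)c4O[Si](C)(C)C(C)(C)C)cc3)c2c1 | intermediate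
18 | bis-silyl macrocycle (7R,8S): 21-membered ring, free C7 hydroxyl, ring A O-TBS ether, C9 O-TBDPS ether | COc1cc2cc(c1O[Si](C)(C)C(C)(C)C)Oc1ccc(cc1)/C=C/C(=O)NCCc1c[nH]c3ccc(cc13)O[C@@H](CO[Si](C(C)(C)C)(c1ccccc1)c1ccccc1)[C@@H]2O | intermediate
19 | CNP0276372.1, the (7R,8S) macrocycle with free phenol, C7 hydroxyl and C9 hydroxyl | COc1cc2cc(c1O)Oc1ccc(cc1)/C=C/C(=O)NCCc1c[nH]c3ccc(cc13)O[C@@H](CO)[C@@H]2O | target

**Step count and risks**

Total: 12 steps. Longest linear sequence: 8 steps (steps 1–4 and 9–12, from 1).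

Steps most likely to fail:

Step 11. The aryl group may add with poor facial discrimination, because the conformation of the 21-membered transition state can override the Felkin–Anh preference; bimolecular coupling or simple reduction of the C–I bond may also compete. The fallback sets the C7 centre by reduction instead of addition. Setting out from 16, the ring is closed as in step 11 without regard to selectivity, and the mixture of 18 and its C7 epimer, the (7S,8S) bis-silyl macrocycle F1, is oxidised as a whole (Dess–Martin periodinane, CH2Cl2, 0 °C) to the macrocyclic α-aryloxy aryl ketone F2. This is reduced at low temperature with catecholborane under the (R)-configured methyl oxazaborolidine (Corey–Bakshi–Shibata reduction, ring A taken as the large group), a non-basic reagent that should not enolise C8, and the route is rejoined at 18.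

Step 7. The redox condensation may stall or be diverted (elimination of the activated alcohol, alkylation of the reduced azodicarboxylate), because the carbinol is secondary and flanked by two alkoxymethyl groups and the hydroxyindole is only moderately acidic. The fallback replaces in situ activation by a sulfonate displacement. Setting out from 10, mesylation (MsCl, Et3N, CH2Cl2, 0 °C) gives (2S)-1-(benzyloxy)-3-[(tert-butyldiphenylsilyl)oxy]propan-2-yl methanesulfonate F3, and the cesium phenoxide of 12 (Cs2CO3, DMF, 70 °C) displaces it by SN2 with the same inversion, coming back to the route at 13.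

Step 10. The α-aryloxy aldehyde may lose configurational purity through enolisation during oxidation or work-up, and the electron-rich indole may be attacked by the oxidant. The fallback reaches the aldehyde by reduction from the ester level, so no oxidant is used. It sets out from 12 and comes back to the route at 16:
- Commercial methyl (R)-2,3-dihydroxypropanoate is silylated at its primary hydroxyl (TBDPSCl, imidazole) to methyl (2R)-3-[(tert-butyldiphenylsilyl)oxy]-2-hydroxypropanoate F4.
- Mitsunobu reaction with 12 (PPh3, DIAD, inversion) gives the (2S)-aryloxy ester F5.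
- Hydrogenolysis of the carbamate (H2, Pd on carbon, EtOAc–AcOH) gives the amino ester F6, which is coupled at once with acid 8 (DIC, HOBt) to the amide ester F7.
- DIBAL-H (CH2Cl2, −78 °C, enough to cover the two N–H bonds) stops at the aluminium hemiacetal of the α-aryloxy ester and gives 16 on work-up with aqueous potassium sodium tartrate.

**Further compounds**

F1 | step 11 | (7S,8S) epimer of bis-silyl macrocycle 18 | COc1cc2cc(c1O[Si](C)(C)C(C)(C)C)Oc1ccc(cc1)/C=C/C(=O)NCCc1c[nH]c3ccc(cc13)O[C@@H](CO[Si](C(C)(C)C)(c1ccccc1)c1ccccc1)[C@H]2O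
F2 | step 11 | macrocyclic C7 ketone (8S), bis-silyl protected | COc1cc2cc(c1O[Si](C)(C)C(C)(C)C)Oc1ccc(cc1)/C=C/C(=O)NCCc1c[nH]c3ccc(cc13)O[C@@H](CO[Si](C(C)(C)C)(c1ccccc1)c1ccccc1)C2=O
F3 | step 7 | (2S)-1-(benzyloxy)-3-[(tert-butyldiphenylsilyl)oxy]propan-2-yl methanesulfonate | CS(=O)(=O)O[C@@H](COCc1ccccc1)CO[Si](c1ccccc1)(c1ccccc1)C(C)(C)C
F4 | step 10 | methyl (2R)-3-[(tert-butyldiphenylsilyl)oxy]-2-hydroxypropanoate | COC(=O)[C@H](O)CO[Si](c1ccccc1)(c1ccccc1)C(C)(C)C
F5 | step 10 | methyl (2S)-2-[(3-{2-[(benzyloxycarbonyl)amino]ethyl}-1H-indol-5-yl)oxy]-3-[(tert-butyldiphenylsilyl)oxy]propanoate | COC(=O)[C@@H](Oc1ccc2[nH]cc(CCNC(=O)OCc3ccccc3)c2c1)CO[Si](c1ccccc1)(c1ccccc1)C(C)(C)C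
F6 | step 10 | methyl (2S)-2-{[3-(2-aminoethyl)-1H-indol-5-yl]oxy}-3-[(tert-butyldiphenylsilyl)oxy]propanoate | COC(=O)[C@@H](Oc1ccc2[nH]cc(CCN)c2c1)CO[Si](c1ccccc1)(c1ccccc1)C(C)(C)C
F7 | step 10 | methyl (2S)-2-{[3-(2-{(E)-3-[4-(2-{[tert-butyl(dimethyl)silyl]oxy}-5-iodo-3-methoxyphenoxy)phenyl]acrylamido}ethyl)-1H-indol-5-yl]oxy}-3-[(tert-butyldiphenylsilyl)oxy]propanoate | COC(=O)[C@@H](Oc1ccc2[nH]cc(CCNC(=O)/C=C/c3ccc(Oc4cc(I)cc(OC)c4O[Si](C)(C)C(C)(C)C)cc3)c2c1)CO[Si](c1ccccc1)(c1ccccc1)C(C)(C)C
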